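Remark: ring atoms carry carvone numbers (C1 carbonyl, C2 methyl-bearing, C3, C4, C5 isopropenyl-bearing, C6 acyloxy-bearing). The SMILES is read as the (1S,3R,4R,6S) epoxy ketone of the (S)-carvone series, with the oxirane oxygen and the C6 acyloxy group both trans to the isopropenyl group; ylide 2 is taken as a catalogue reagent.

## The problem

The target is a single cyclohexanone ring in which every carbon except C4 is functionalized: a C2–C3 oxirane, the C1 ketone, an ester oxygen at C6 and the isopropenyl group at C5. Of the four stereocentres only C5 can be bought, in (S)-carvone, so C5 has to control the other three. C2 is tied to C3 by the cis-fused oxirane, so the real task is to place the C3 oxygen and the C6 oxygen on the ring face opposite the isopropenyl group. C6 is α to the ketone and can epimerize, and the α,β-epoxy ketone does not tolerate strong nucleophiles or prolonged base. The side chain carries two enoates and a primary allylic ester, which alkaline hydroperoxide would attack, and the isopropenyl group reacts with peracids and dioxiranes. The ester is a secondary α-ketol ester next to a substituted carbon, so a late esterification has to be done on a hindered, epimerizable alcohol. The enabling feature is that the oxirane oxygen on C3 and the ester oxygen on C6 lie 1,4 to each other across the six-membered ring and on the same face, with C1 and C2 between them. The ring is therefore the formal adduct of one O2 molecule across C3 and C6 of a cyclohexa-1,3-diene (C6=C1–C2=C3) whose C1 oxygen already carries the side-chain acyl group: target 13 is an isomer of dienyl ester 10 plus O2.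

## Retrosynthesis

**13 back to 10.** The C6–O acyl bond is moved back to the C1 oxygen and the C1–O/C6 oxirane is re-closed, which gives syn-bis-epoxide 12, an enol ester epoxide. The two oxiranes of 12 are then merged into the O–O bridge of endoperoxide 11, and the C3–O and C6–O bonds are cut to give dienyl ester 10 and O2. The neighbouring cuts (the ester C6–O bond alone, or the oxirane alone) each remove one oxygen and leave the other to a separate oxidation with its own face selectivity. This cut removes both ring oxygens and three stereocentres at once, and the cis C3–O/C6–O relation comes from a suprafacial cycloaddition. Precursor 10 is a flat diene with one stereocentre and the complete carbon skeleton. The forward reaction must add O2 anti to the C5 substituent, leave three other alkenes alone, and transfer the acyl group from O1 to O6 without breaking the C6–O bond.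

**10 back to 8 and 7.** The enol ester O–acyl bond is cut to give (S)-carvone 8 and acid chloride 7. This is the only union of the two halves, so the side chain first serves as the diene-forming enol substituent and then ends up as the C6 ester, and no separate esterification of a ketol is needed. The forward reaction needs kinetic α′-enolization at C6 and O-acylation rather than C-acylation.

**7 back to 3 and 4.** The acid chloride comes from acid 6, which comes from tert-butyl ester 5. The inner ester bond of 5 is cut to hydroxy ester 3 and tigloyl chloride 4. A tert-butyl ester is chosen because it can be removed with acid without touching the allylic tiglate, which base hydrolysis would not allow.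

**3 back to 1 and 2.** The trisubstituted C=C bond is cut by a Wittig disconnection to glycolaldehyde dimer 1 and the stabilized ylide 2, which should give the (E)-enoate directly with the free hydroxyl in place.

## Roads not taken

**Alternative 1:** (the obvious route) Epoxidize first, oxygenate C6 second, esterify last. (S)-Carvone 8 would be converted by Weitz–Scheffer epoxidation into trans-epoxy ketone A1, the C6 enolate or silyl enol ether of A1 hydroxylated (Rubottom) to ketol A2, and A2 esterified with acid 6. The forward key step is the electrophilic hydroxylation of the C6 enolate of A1.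
- It needs four operations on the terpene and three stoichiometric oxidant or base events; the chosen plan needs two operations and one O2.
- C2/C3 and C6 come from two unrelated face selections, whereas the chosen plan fixes their cis relation in one cycloaddition.
- Strong base is put on an epoxy ketone, the electrophilic oxidant must choose the enol ether over the isopropenyl group, and the valuable acid is attached last to a hindered, epimerizable ketol.
- It is kept as the fallback because every step is known.

**Alternative 2:** Form the C6–O bond oxidatively with the whole acid. (S)-Carvone 8 and acid 6 would be coupled by α′-acyloxylation with Mn(OAc)3 (trivalent manganese) or a hypervalent iodine reagent to give trans-6-acyloxycarvone A3, followed by nucleophilic epoxidation of the enone.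
- The manganese enolate/radical is trapped by carboxylate with little facial control at C6, and acetate competes with the valuable acid as ligand.
- The closing alkaline hydroperoxide step would meet two enoates, an allylic ester and an α-acyloxy ketone, so ester cleavage, acyl migration and C6 epimerization are to be expected.
- The chosen plan uses no basic peroxide at all.

**Alternative 3:** Direct the oxirane with a hydroxyl group. The C1 ketone of A3 would be reduced to allylic alcohol A4 with the C1 hydroxyl on the face opposite the isopropenyl group, A4 epoxidized with VO(acac)2/t-BuOOH to epoxy alcohol A5, and A5 oxidized at C1 to give 13.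
- Small hydrides deliver the equatorial C1 alcohol, cis to the isopropenyl group, which is the wrong face for delivery, so an inversion would be needed.
- The cis-vicinal hydroxy ester in A4 and A5 invites 1,2-acyl migration.
- The C1 oxidation state is removed and restored, which costs four or five steps for what the chosen plan does in one flask.

Key step: step 6

## Route

Step 1
Reactants: 1 glycolaldehyde dimer (2,5-dihydroxy-1,4-dioxane); 2 tert-butyl 2-(triphenylphosphoranylidene)propanoate
Product: 3 tert-butyl (2E)-4-hydroxy-2-methylbut-2-enoate
Conditions: THF, 65 °C (0.5 equiv of 1)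
Reagents that add atoms: none
Why: Wittig olefination of glycolaldehyde, released from its dimer on heating, by a stabilized α-branched ylide; such ylides should give the (E)-trisubstituted enoate, and any (Z)-isomer is removed by chromatography.

Step 2
Reactants: 3 tert-butyl (2E)-4-hydroxy-2-methylbut-2-enoate; 4 tigloyl chloride ((2E)-2-methylbut-2-enoyl chloride)
Product: 5 tert-butyl (2E)-2-methyl-4-{[(2E)-2-methylbut-2-enoyl]oxy}but-2-enoate
Conditions: pyridine, 4-(dimethylamino)pyridine (DMAP, 5 mol %), CH2Cl2, 0 °C → rt
Reagents that add atoms: none
Why: Acylation of a primary allylic alcohol by an acid chloride under nucleophilic catalysis; pyridine is too weak a base to form the vinylketene from 4, so the (E)-tiglate should stay conjugated and keep its geometry.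

Step 3
Reactants: 5 tert-butyl (2E)-2-methyl-4-{[(2E)-2-methylbut-2-enoyl]oxy}but-2-enoate
Product: 6 (2E)-2-methyl-4-{[(2E)-2-methylbut-2-enoyl]oxy}but-2-enoic acid
Conditions: CF3CO2H/CH2Cl2 (1:4), 0 °C → rt
Reagents that add atoms: none
Why: Acidolysis of the tert-butyl ester through the tert-butyl cation (E1, isobutene lost); the primary allylic tiglate should not ionize because its allyl cation would be conjugated with an ester carbonyl.

Step 4
Reactants: 6 (2E)-2-methyl-4-{[(2E)-2-methylbut-2-enoyl]oxy}but-2-enoic acid
Product: 7 (2E)-2-methyl-4-{[(2E)-2-methylbut-2-enoyl]oxy}but-2-enoyl chloride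
Conditions: (COCl)2, DMF (cat.), CH2Cl2, 0 °C → rt; evaporate, use crude
Reagents that add atoms: oxalyl chloride, O=C(Cl)C(=O)Cl
Why: Acid chloride formation through the Vilsmeier-type chloroiminium species from DMF and oxalyl chloride; only gases are released, so crude 7 can be used directly and neither alkene geometry is touched.

Step 5
Reactants: 8 (S)-(+)-carvone ((5S)-2-methyl-5-(prop-1-en-2-yl)cyclohex-2-en-1-one); 7 (2E)-2-methyl-4-{[(2E)-2-methylbut-2-enoyl]oxy}but-2-enoyl chloride
Product: 10 (3S)-6-methyl-3-(prop-1-en-2-yl)cyclohexa-1,5-dien-1-yl (2E)-2-methyl-4-{[(2E)-2-methylbut-2-enoyl]oxy}but-2-enoate, via lithium dienolate 9 (not isolated)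
Conditions: LiN(iPr)2, THF, −78 °C; N,N′-dimethylpropyleneurea (DMPU); then 7, −78 → −40 °C
Reagents that add atoms: none
Why: Kinetic α′-deprotonation of the enone at C6 gives the cross-conjugated dienolate 9, which should be O-acylated by the hindered α-branched acid chloride in the presence of DMPU (enol ester formation from a lithium enolate); C5 is not touched.

Step 6
Reactants: 10 (3S)-6-methyl-3-(prop-1-en-2-yl)cyclohexa-1,5-dien-1-yl (2E)-2-methyl-4-{[(2E)-2-methylbut-2-enoyl]oxy}but-2-enoate
Product: 13 (1S,3R,4R,6S)-1-methyl-2-oxo-4-(prop-1-en-2-yl)-7-oxabicyclo[4.1.0]heptan-3-yl (2E)-2-methyl-4-{[(2E)-2-methylbut-2-enoyl]oxy}but-2-enoate, via endoperoxide 11 (not isolated), via bis-epoxide 12 (not isolated)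
Conditions: O2, 5,10,15,20-tetraphenylporphyrin (H2TPP, 1 mol %), white LED, CH2Cl2, −78 °C; Ar purge, lamp off; Co(TPP) (5 mol %), −40 → 0 °C; then DMAP (20 mol %), 0 °C → rt
Reagents that add atoms: dioxygen, O=O
Why: Proposed new method: singlet oxygen adds suprafacially across C3 and C6 of the cyclohexa-1,3-diene of 10 in a [4+2] cycloaddition (the known photooxygenation of cyclic 1,3-dienes), which closes the 2,3-dioxabicyclo[2.2.2]octene ring of 11 and puts both new C–O bonds on one face. That face should be the one anti to the C5 isopropenyl group, which sits on the carbon next to the diene terminus C6, so C3 and C6 are set by C5; the isopropenyl group and the two tiglate-type alkenes should be left alone because the electrophilic oxidant reacts far faster with an s-cis diene than with a 1,1-disubstituted or an electron-poor alkene. Co(TPP) (divalent cobalt) then splits the O–O bond by single-electron transfer; the oxygen on C3 closes the C2–C3 oxirane by 3-exo-trig addition to C2 of the enol ester double bond, and the C1 radical closes the second oxirane on the cobalt-bound C6 oxygen (3-exo homolytic substitution), which returns the catalyst and gives syn-bis-epoxide 12. This is the known endoperoxide to syn-bis-epoxide isomerization, not yet shown for an endoperoxide whose bridge alkene is an enol ester; C2 is fixed because its oxygen is delivered from C3 within the ring. In 12 the C1–C6 oxirane is an enol ester epoxide: DMAP attacks the ester carbonyl, the hemiketal alkoxide at C1 collapses to the ketone with opening of the C1–O oxirane bond, and the C6 alkoxide takes the acyl group back from the acylpyridinium ion. The C6–O bond is never broken, so C6 keeps the configuration set in the cycloaddition. The closest known reactions are the acid- or heat-induced rearrangement of enol ester epoxides to α-acyloxy ketones, which can invert the migration terminus, and their basic hydrolysis to α-hydroxy ketones with retention, which is why nucleophilic catalysis is chosen here. The step needs face selectivity in the cycloaddition and completion of the cobalt stage before DMAP is added, since base on 11 would open the peroxide by Kornblum–DeLaMare elimination.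

## Compound list

1 | glycolaldehyde dimer (2,5-dihydroxy-1,4-dioxane) | OC1COC(O)CO1 | starting material
2 | tert-butyl 2-(triphenylphosphoranylidene)propanoate | CC(=P(c1ccccc1)(c1ccccc1)c1ccccc1)C(=O)OC(C)(C)C | starting material
3 | tert-butyl (2E)-4-hydroxy-2-methylbut-2-enoate | CC(C)(C)OC(=O)/C(C)=C/CO | intermediate
4 | tigloyl chloride, (2E)-2-methylbut-2-enoyl chloride | O=C(Cl)/C(C)=C/C | starting material
5 | tert-butyl (2E)-2-methyl-4-{[(2E)-2-methylbut-2-enoyl]oxy}but-2-enoate | CC(C)(C)OC(=O)/C(C)=C/COC(=O)/C(C)=C/C | intermediate
6 | (2E)-2-methyl-4-{[(2E)-2-methylbut-2-enoyl]oxy}but-2-enoic acid | OC(=O)/C(C)=C/COC(=O)/C(C)=C/C | intermediate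
7 | (2E)-2-methyl-4-{[(2E)-2-methylbut-2-enoyl]oxy}but-2-enoyl chloride | ClC(=O)/C(C)=C/COC(=O)/C(C)=C/C | intermediate
8 | (S)-(+)-carvone, (5S)-2-methyl-5-(prop-1-en-2-yl)cyclohex-2-en-1-one | CC1=CC[C@@H](CC1=O)C(C)=C | starting material
9 | lithium (3S)-6-methyl-3-(prop-1-en-2-yl)cyclohexa-1,5-dien-1-olate (kinetic C1=C6 dienolate of 8) | C=C(C)[C@H]1CC=C(C)C([O-])=C1.[Li+] | intermediate
10 | (3S)-6-methyl-3-(prop-1-en-2-yl)cyclohexa-1,5-dien-1-yl (2E)-2-methyl-4-{[(2E)-2-methylbut-2-enoyl]oxy}but-2-enoate (C6=C1–C2=C3 dienyl ester of carvone) | C=C(C)[C@H]1CC=C(C)C(OC(=O)/C(C)=C/COC(=O)/C(C)=C/C)=C1 | intermediate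
11 | endoperoxide: 2,3-dioxabicyclo[2.2.2]oct-5-ene with the O–O bridge from C3 to C6 on the face anti to the C5 isopropenyl group, bridge alkene C1(O-acyl)=C2(CH3), acyl = side chain of 6 | C=C(C)[C@H]1C[C@@H]2OO[C@H]1C(OC(=O)/C(C)=C/COC(=O)/C(C)=C/C)=C2C | intermediate
12 | syn-bis-epoxide: C2–C3 oxirane and C1–C6 oxirane both on the face anti to the isopropenyl group, acyloxy group on C1 | C=C(C)[C@H]1C[C@@H]2O[C@]2(C)[C@]3(OC(=O)/C(C)=C/COC(=O)/C(C)=C/C)O[C@H]13 | intermediate
13 | (1S,3R,4R,6S)-1-methyl-2-oxo-4-(prop-1-en-2-yl)-7-oxabicyclo[4.1.0]heptan-3-yl (2E)-2-methyl-4-{[(2E)-2-methylbut-2-enoyl]oxy}but-2-enoate | C=C(C)[C@H]1C[C@@H]2O[C@]2(C)C(=O)[C@@H]1OC(=O)/C(C)=C/COC(=O)/C(C)=C/C | target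

## Step count and least certain steps

Total step count: 6. Longest linear sequence: 6 steps (1 and 2 → 3 → 5 → 6 → 7 → 10 → 13); (S)-carvone 8 enters two steps before the target.

**Step 6 (key step, proposed new method).** Three things can go wrong.
- Facial discrimination in the cycloaddition may be poor, because singlet oxygen is a small dienophile and feels the substituent on the carbon next to the diene terminus only weakly. This would give the diastereomer with both oxygens cis to the isopropenyl group alongside 13.
- The C6 alkoxyl radical may fragment by β-scission toward the allyl-stabilized C5 radical, or shift hydrogen to give a hydroxy enone, instead of closing 3-exo to the bis-epoxide.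
- The acyl group may shift by the intramolecular thermal or acid path before DMAP acts, which would invert C6.

Fallback by known chemistry, setting out from 8 and returning at 13: Weitz–Scheffer epoxidation of 8 (H2O2, NaOH, MeOH, 0 °C) should give the trans-epoxy ketone F1. Kinetic enolization at C6 (LiN(iPr)2, THF, −78 °C) and silylation with Me3SiCl should give the silyl enol ether F2. Rubottom oxidation with dimethyldioxirane at −78 °C and mild acid work-up should give the hydroxy ketone F3, with the oxidant entering anti to the neighbouring isopropenyl group. Acylation of F3 with acid chloride 7 (pyridine, DMAP, CH2Cl2, 0 °C) returns to the route at target 13.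

**Step 5.** C-acylation at C6 may compete with O-acylation, and the enolate or the amine may deprotonate the acid chloride at the γ-position to a vinylketene, which would lead to deconjugated products. Fallback, setting out from 8 and 6 and returning at 10: 8 is converted (LiN(iPr)2, then Me3SiCl, THF, −78 °C) into the trimethylsilyl dienol ether F4, and acid 6 (cyanuric fluoride, pyridine, CH2Cl2) into the acyl fluoride F5. Fluoride-catalysed O-acylation of F4 with F5 (Bu4NF, cat., THF, 0 °C) is regiospecific for oxygen because the naked enolate is acylated and re-releases fluoride, and it gives 10 without amine or lithium salts present.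

**Step 1.** Free glycolaldehyde may oligomerize or undergo aldol self-condensation faster than it is olefinated, and some (Z)-olefination followed by lactonization may occur. Fallback, setting out from 4 and returning at 5, which avoids glycolaldehyde and steps 1 and 2 altogether: tigloyl chloride 4 acylates allyl alcohol (pyridine, CH2Cl2, 0 °C) to give allyl tiglate F6. Cross-metathesis of F6 with excess tert-butyl methacrylate (second-generation Hoveyda–Grubbs catalyst, CH2Cl2, 40 °C) should form the (E)-trisubstituted enoate 5, the internal tiglate alkene being too hindered and electron-poor to take part.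

## Further compounds

F1 | step 6 | (1S,4S,6S)-1-methyl-4-(prop-1-en-2-yl)-7-oxabicyclo[4.1.0]heptan-2-one (trans-carvone epoxide) | C=C(C)[C@H]1C[C@@H]2O[C@]2(C)C(=O)C1
F2 | step 6 | trimethylsilyl enol ether (C1=C6) of F1 | C=C(C)[C@H]1C[C@@H]2O[C@]2(C)C(O[Si](C)(C)C)=C1
F3 | step 6 | (1S,3R,4R,6S)-3-hydroxy-1-methyl-4-(prop-1-en-2-yl)-7-oxabicyclo[4.1.0]heptan-2-one | C=C(C)[C@H]1C[C@@H]2O[C@]2(C)C(=O)[C@@H]1O
F4 | step 5 | trimethyl{[(3S)-6-methyl-3-(prop-1-en-2-yl)cyclohexa-1,5-dien-1-yl]oxy}silane | C=C(C)[C@H]1CC=C(C)C(O[Si](C)(C)C)=C1
F5 | step 5 | (2E)-2-methyl-4-{[(2E)-2-methylbut-2-enoyl]oxy}but-2-enoyl fluoride | O=C(F)/C(C)=C/COC(=O)/C(C)=C/C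
F6 | step 1 | prop-2-en-1-yl (2E)-2-methylbut-2-enoate (allyl tiglate) | C=CCOC(=O)/C(C)=C/C
A1 | alternative 1 | (1S,4S,6S)-1-methyl-4-(prop-1-en-2-yl)-7-oxabicyclo[4.1.0]heptan-2-one | C=C(C)[C@H]1C[C@@H]2O[C@]2(C)C(=O)C1
A2 | alternative 1 | (1S,3R,4R,6S)-3-hydroxy-1-methyl-4-(prop-1-en-2-yl)-7-oxabicyclo[4.1.0]heptan-2-one | C=C(C)[C@H]1C[C@@H]2O[C@]2(C)C(=O)[C@@H]1O
A3 | alternative 2 | (1R,6R)-3-methyl-2-oxo-6-(prop-1-en-2-yl)cyclohex-3-en-1-yl (2E)-2-methyl-4-{[(2E)-2-methylbut-2-enoyl]oxy}but-2-enoate (trans-6-acyloxycarvone) | C=C(C)[C@H]1CC=C(C)C(=O)[C@@H]1OC(=O)/C(C)=C/COC(=O)/C(C)=C/C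
A4 | alternative 3 | allylic alcohol from A3: C1 hydroxyl cis to the C6 acyloxy group and trans to the isopropenyl group | C=C(C)[C@H]1CC=C(C)[C@H](O)[C@@H]1OC(=O)/C(C)=C/COC(=O)/C(C)=C/C
A5 | alternative 3 | epoxy alcohol from A4: C2–C3 oxirane cis to the C1 hydroxyl and the C6 acyloxy group | C=C(C)[C@H]1C[C@@H]2O[C@]2(C)[C@H](O)[C@@H]1OC(=O)/C(C)=C/COC(=O)/C(C)=C/C
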